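1. 2 questions stand on this flask, and I answer both from one ratio of readings.

| flask | starting material | second substrate | free catalyst | added ligand | remark |
|---|---|---|---|---|---|
| larch | 0.42 M | 1 equiv | 0.74 mol% | 9.3 mM | run made earlier |
| maple | 0.42 M | 4 equiv | 0.74 mol% | 9.3 mM | run made earlier |
| oak | 0.42 M | 2 equiv | 0.37 mol% | 9.3 mM | run made earlier |
| flask | 0.42 M | 2.00 equiv | 0.74 mol% | 9.3 mM |  |

| run | time / h | target / % | starting material / % |
|---|---|---|---|
| larch | 0.833 | 8 | 93 |
| larch | 1.50 | 13 | 88 |
| larch | 2.50 | 19 | 78 |
| larch | 3.00 | 21 | 81 |
| larch | 4.00 | 28 | 70 |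
| larch | 5.00 | 31 | 68 |
| maple | 0.417 | 2 | 94 |
| maple | 0.667 | 6 | 94 |
| maple | 1.00 | 4 | 97 |
| maple | 2.00 | 10 | 90 |
| maple | 3.00 | 14 | 84 |
| maple | 5.00 | 27 | 75 |
| oak | 0.417 | 2 | 98 |
| oak | 0.667 | 6 | 99 |
| oak | 1.33 | 2 | 99 |
| oak | 2.50 | 8 | 92 |
| oak | 5.00 | 14 | 84 |

(scatter of a reading: 2 percentage points)

- the numbers in the tables scatter by 2 percentage points (one standard deviation)
- what is bound to the catalyst counts as converted

* factor on the rate of making target when 5.0% of the starting material are converted if free catalyst is charged twice over
* factor on the rate when 5.0% of the starting material are converted if free catalyst is charged at 4 mol% instead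

2. To whoever takes over: the flask was charged with starting material, 2.00 equiv of second substrate, 0.74 mol% of free catalyst and 9.3 mM of added ligand.
3. When you come at 5.00 h, I expect about 27% to 31% target in the flask, the readings of maple and larch, whose second substrate charges of 4 equiv and 1 equiv lie on either side of its charge.
4. Leave the catalyst charge alone. Oak, with half the loading, reads 14% target at that same time.
5. I let the mean of larch and maple stand, as a guess, for 2.00 equiv of second substrate at the loading of this flask, and divide it by oak, so time drops out. This gives 2.07, the loading gain: target at one time with twice the catalyst, over target at that time without the doubling. It is a reading, each figure scattered by 2 percentage points.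
6. The gain gives a catalyst order of 1.05. I carry that order upward from the loadings of the runs, which is an extrapolation, so I take the gain as my factor for doubling, and my own factor for 4 mol% is 5.89.
7. The forecast says 2.2 (from 1.8 to 2.8) and 6.5 (from 4.3 to 10.5), on the ground that “the catalyst order is about 1 or slightly higher”. Its second factor stands above mine.

The simulation gives 2.09 and 6.21.

    catalyst intermediate A → free catalyst + target (k = 18.5 h⁻¹)
    free catalyst + added ligand ⇌ idle complex, settled at all times (K = 4100 M⁻¹)
    starting material + free catalyst ⇌ catalyst intermediate A (K = 746 M⁻¹, k = 2440 M⁻¹ h⁻¹)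
    catalyst intermediate B → free catalyst + second product (k = 24.3 h⁻¹)
    second substrate + free catalyst ⇌ catalyst intermediate B (K = 22.0 M⁻¹, k = 3160 M⁻¹ h⁻¹)

Beside these stand the gain of 2.07 and my 5.89 for 4 mol%, which is lower. In the flask, catalyst intermediate A passes on to target at 18.5 h⁻¹ and falls back at 3.27 h⁻¹, a ratio of 5.66. After 4.00 h it holds 42.0% of the catalyst, against 39.3% in idle complex, 17.6% in catalyst intermediate B and 1.19% as free catalyst.

The earlier runs and the new flask were generated by integration with constants of no real substance, and the scatter is random.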